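**Plan**

1. Locants: ring O1, C2 (guaiacyl), C3 (CH2OH), C4, C5 (OCH2); C7' is the exocyclic carbinol carbon on C4; Piv = pivaloyl. The target is read as (2S,3R,4S,7'R): all-trans ring, C4/C7' erythro.
2. Enabling feature: O1–C5H2–C4–C7'(OH)Ar is a 1,3-dioxygen unit whose C5 is an unsubstituted OCH2 and whose C7' is benzylic. It is the Markovnikov adduct of an oxocarbenium ion O1=C5H2(+) and an oxygen nucleophile across an (E)-styrene C4=C7', so the retrosynthesis cuts C4–C5 and C7'–O together (oxonium-Prins closure, formaldehyde as C5).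
3. The acyclic homoallylic alcohol is then cut at C2–C3 (Evans syn-aldol of O-pivaloylvanillin with an N-styrylacetyl oxazolidinone), and the styrylacetic acid at C4=C7' (Wittig).
4. Forward: Wittig, imide, aldol (joins the two aryl halves), reductive auxiliary removal, primary acetate, Prins closure of the only ring, one global deacylation.
5. Stereochemistry: C2 and C3 come from (S)-4-benzyl-2-oxazolidinone (syn aldol = 2,3-trans in the ring); C4 and C7' are both relayed in the Prins step (3,4-trans from C3, C7' by anti addition to the E alkene).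
6. Helpers: pivalates on the three phenols (they damp benzylic ionisation, 2-oxonia-Cope and alkene protonation), acetate on the primary OH, trifluoroacetate as the captured nucleophile; all five acyl groups leave in the last step.

Key step: step 8

Step 1
Reactants: 1 3,4-dihydroxybenzaldehyde
Product: 2 4-formyl-1,2-phenylene bis(2,2-dimethylpropanoate)
Conditions: PivCl (2.3 equiv), Et3N, DMAP (cat.), CH2Cl2, 0 °C to rt
Reagents that add atoms: pivaloyl chloride, CC(C)(C)C(Cl)=O
Why: DMAP-catalysed esterification of both phenols should be clean, and the pivalates are chosen because they are acid-stable, hindered and electron-withdrawing.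

Step 2
Reactants: 2 4-formyl-1,2-phenylene bis(2,2-dimethylpropanoate); 3 (2-carboxyethyl)triphenylphosphonium bromide
Product: 5 (E)-4-[3,4-bis(pivaloyloxy)phenyl]but-3-enoic acid, via carboxylate ylide 4 (not isolated)
Conditions: 3 (1.15 equiv), NaN(SiMe3)2 (2.25 equiv), THF, −78 to 0 °C; then 2, −78 °C to rt; aq. HCl to pH 3
Reagents that add atoms: none
Why: Wittig olefination with a carboxylate-bearing ylide, which is expected to give the E alkene with aromatic aldehydes, while the aldehyde should react far faster than the hindered aryl pivalates.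

Step 3
Reactants: 5 (E)-4-[3,4-bis(pivaloyloxy)phenyl]but-3-enoic acid; 6 (S)-4-benzyl-2-oxazolidinone
Product: 8 (S)-4-benzyl-3-{(E)-4-[3,4-bis(pivaloyloxy)phenyl]but-3-enoyl}oxazolidin-2-one, via mixed pivalic anhydride 7 (not isolated)
Conditions: PivCl (1.05 equiv), Et3N (2.5 equiv), THF, −20 °C; then 6, LiCl, −20 °C to rt
Reagents that add atoms: none
Why: N-acylation of the oxazolidinone through the mixed pivalic anhydride (LiCl/Et3N protocol) should occur at the unhindered butenoyl carbonyl, with no strong base to touch the aryl esters or the alkene.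

Step 4
Reactants: 9 vanillin (4-hydroxy-3-methoxybenzaldehyde)
Product: 10 4-formyl-2-methoxyphenyl pivalate
Conditions: PivCl (1.2 equiv), Et3N, DMAP (cat.), CH2Cl2, 0 °C to rt
Reagents that add atoms: pivaloyl chloride, CC(C)(C)C(Cl)=O
Why: DMAP-catalysed phenol esterification, which should turn the para oxygen of the future C2 aryl ring from a strong donor into a weak one.

Step 5
Reactants: 8 (S)-4-benzyl-3-{(E)-4-[3,4-bis(pivaloyloxy)phenyl]but-3-enoyl}oxazolidin-2-one; 10 4-formyl-2-methoxyphenyl pivalate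
Product: 12 (S)-4-benzyl-3-{(2S,3E)-4-[3,4-bis(pivaloyloxy)phenyl]-2-[(S)-hydroxy(3-methoxy-4-pivaloyloxyphenyl)methyl]but-3-enoyl}oxazolidin-2-one, via dibutylboron Z-dienolate 11 (not isolated)
Conditions: Bu2BOTf (1.2 equiv), iPr2NEt (1.4 equiv), CH2Cl2, −78 to 0 °C; then 10, −78 to 0 °C; pH 7 buffer, MeOH, 30% H2O2, 0 °C
Reagents that add atoms: none
Why: Evans syn-aldol, in which the Z boron dienolate should react at its α-carbon through a closed Zimmerman–Traxler chair on the face away from the benzyl group, setting C2 (S) and C3 together as the syn pair that becomes 2,3-trans in the ring.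

Step 6
Reactants: 12 (S)-4-benzyl-3-{(2S,3E)-4-[3,4-bis(pivaloyloxy)phenyl]-2-[(S)-hydroxy(3-methoxy-4-pivaloyloxyphenyl)methyl]but-3-enoyl}oxazolidin-2-one
Product: 13 4-{(1S,2R,3E)-4-[3,4-bis(pivaloyloxy)phenyl]-1-hydroxy-2-(hydroxymethyl)but-3-en-1-yl}-2-methoxyphenyl pivalate
Conditions: NaBH4 (3 equiv), THF/H2O 4:1, 0 °C
Reagents that add atoms: none
Why: Borohydride reduction of the N-acyloxazolidinone at its exocyclic carbonyl should release the primary alcohol and the auxiliary faster than it attacks the hindered aryl pivalates, and C3 keeps its configuration because reduction outruns enolisation at 0 °C.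

Step 7
Reactants: 13 4-{(1S,2R,3E)-4-[3,4-bis(pivaloyloxy)phenyl]-1-hydroxy-2-(hydroxymethyl)but-3-en-1-yl}-2-methoxyphenyl pivalate
Product: 14 (2R,3E)-4-[3,4-bis(pivaloyloxy)phenyl]-2-[(S)-hydroxy(3-methoxy-4-pivaloyloxyphenyl)methyl]but-3-en-1-yl acetate
Conditions: AcCl (1.05 equiv), 2,4,6-collidine, CH2Cl2, −78 °C
Reagents that add atoms: acetyl chloride, CC(Cl)=O
Why: Low-temperature acylation with AcCl/collidine should be selective for the primary hydroxyl over the hindered secondary benzylic one, leaving the oxygen that becomes O1 free.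

Step 8
Reactants: 14 (2R,3E)-4-[3,4-bis(pivaloyloxy)phenyl]-2-[(S)-hydroxy(3-methoxy-4-pivaloyloxyphenyl)methyl]but-3-en-1-yl acetate
Product: 17 {(2S,3R,4S)-4-[(R)-[3,4-bis(pivaloyloxy)phenyl](trifluoroacetoxy)methyl]-2-(3-methoxy-4-pivaloyloxyphenyl)tetrahydrofuran-3-yl}methyl acetate, via hemiformal 15 (not isolated), via oxocarbenium ion 16 (not isolated)
Conditions: (CH2O)n (1.5–3 equiv), CF3CO2H (15 equiv), CH2Cl2, 0 °C to rt; volatiles removed with toluene, crude product carried on
Reagents that add atoms: formaldehyde (charged as paraformaldehyde), C=O; trifluoroacetic acid, OC(=O)C(F)(F)F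
Why: Formaldehyde and the secondary alcohol give hemiformal 15, which trifluoroacetic acid ionises to oxocarbenium ion 16 (O1=C5H2+); C4, the β-carbon of the (E)-styrene, attacks C5 in the Markovnikov sense and the developing benzylic cation at C7' is captured by trifluoroacetate. The closest known reaction type is the oxonium-Prins cyclisation of styrenyl homoallylic alcohols with aldehydes to 3-(α-functionalised benzyl)tetrahydrofurans, run under the classical formaldehyde/trifluoroacetic acid Prins protocol. The tetrahydrofuran closes in a mode that is 5-endo with respect to the O1=C5 bond and exo with respect to C4=C7', which cationic closures onto an unsubstituted oxocarbenium carbon tolerate, whereas the alternative attack by C7' (six-membered ring with a secondary cation at C4, or 2-oxonia-Cope) is contra-Markovnikov. C4 is controlled by C3: in the envelope transition state the tether through C2 stands perpendicular to the alkene plane and C7' eclipses the small C3–H, not CH2OAc, which should give 3,4-trans; C7' is controlled by the E geometry, because capture anti to the newly formed C4–C5 bond (aligned with the cationic p orbital) makes the overall addition anti and gives the erythro (4S,7'R) pair. The step needs C4 over C7' attack, cyclisation over ionisation of the benzylic C2–O bond or protonation of the styrene, and kinetic capture over epimerisation at C7'. The pivalates secure these by making the guaiacyl ring a poor cation stabiliser and the catechol ring only a modest donor, so that the benzylic trifluoroacetate should not re-ionise.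

Step 9
Reactants: 17 {(2S,3R,4S)-4-[(R)-[3,4-bis(pivaloyloxy)phenyl](trifluoroacetoxy)methyl]-2-(3-methoxy-4-pivaloyloxyphenyl)tetrahydrofuran-3-yl}methyl acetate
Product: 18 4-[(R)-hydroxy{(3S,4R,5S)-4-(hydroxymethyl)-5-(4-hydroxy-3-methoxyphenyl)tetrahydrofuran-3-yl}methyl]benzene-1,2-diol (target)
Conditions: K2CO3 (5 equiv), degassed MeOH, Ar, 0 °C to rt; then aq. HCl to pH 5
Reagents that add atoms: none
Why: Base-mediated methanolysis (Zemplén-type transesterification) should cleave all five esters at the acyl–oxygen bond, the trifluoroacetate first and the aryl pivalates last, so that no phenoxide is ever para to a benzylic ester and no stereocentre is touched.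

**Compound list**

1 | 3,4-dihydroxybenzaldehyde | O=Cc1ccc(O)c(O)c1 | starting material
2 | 4-formyl-1,2-phenylene bis(2,2-dimethylpropanoate) | O=Cc1ccc(OC(=O)C(C)(C)C)c(OC(=O)C(C)(C)C)c1 | intermediate
3 | (2-carboxyethyl)triphenylphosphonium bromide | OC(=O)CC[P+](c1ccccc1)(c1ccccc1)c1ccccc1.[Br-] | starting material
4 | sodium 3-(triphenylphosphoranylidene)propanoate (carboxylate ylide) | [Na+].[O-]C(=O)CC=P(c1ccccc1)(c1ccccc1)c1ccccc1 | intermediate
5 | (E)-4-[3,4-bis(pivaloyloxy)phenyl]but-3-enoic acid | OC(=O)C/C=C/c1ccc(OC(=O)C(C)(C)C)c(OC(=O)C(C)(C)C)c1 | intermediate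
6 | (S)-4-benzyl-2-oxazolidinone | O=C1N[C@@H](Cc2ccccc2)CO1 | starting material
7 | mixed anhydride of 5 with pivalic acid | CC(C)(C)C(=O)OC(=O)C/C=C/c1ccc(OC(=O)C(C)(C)C)c(OC(=O)C(C)(C)C)c1 | intermediate
8 | (S)-4-benzyl-3-{(E)-4-[3,4-bis(pivaloyloxy)phenyl]but-3-enoyl}oxazolidin-2-one | O=C(C/C=C/c1ccc(OC(=O)C(C)(C)C)c(OC(=O)C(C)(C)C)c1)N1[C@@H](Cc2ccccc2)COC1=O | intermediate
9 | vanillin (4-hydroxy-3-methoxybenzaldehyde) | COc1cc(C=O)ccc1O | starting material
10 | 4-formyl-2-methoxyphenyl pivalate | COc1cc(C=O)ccc1OC(=O)C(C)(C)C | intermediate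
11 | dibutylboron Z-dienolate of 8 | CCCCB(CCCC)O/C(=C\C=C\c1ccc(OC(=O)C(C)(C)C)c(OC(=O)C(C)(C)C)c1)N1[C@@H](Cc2ccccc2)COC1=O | intermediate
12 | (S)-4-benzyl-3-{(2S,3E)-4-[3,4-bis(pivaloyloxy)phenyl]-2-[(S)-hydroxy(3-methoxy-4-pivaloyloxyphenyl)methyl]but-3-enoyl}oxazolidin-2-one | COc1cc([C@H]([C@@H](C(=O)N2[C@@H](Cc3ccccc3)COC2=O)/C=C/c4ccc(OC(=O)C(C)(C)C)c(OC(=O)C(C)(C)C)c4)O)ccc1OC(=O)C(C)(C)C | intermediate
13 | 4-{(1S,2R,3E)-4-[3,4-bis(pivaloyloxy)phenyl]-1-hydroxy-2-(hydroxymethyl)but-3-en-1-yl}-2-methoxyphenyl pivalate | COc1cc([C@H]([C@@H](CO)/C=C/c2ccc(OC(=O)C(C)(C)C)c(OC(=O)C(C)(C)C)c2)O)ccc1OC(=O)C(C)(C)C | intermediate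
14 | (2R,3E)-4-[3,4-bis(pivaloyloxy)phenyl]-2-[(S)-hydroxy(3-methoxy-4-pivaloyloxyphenyl)methyl]but-3-en-1-yl acetate | COc1cc([C@H]([C@@H](COC(C)=O)/C=C/c2ccc(OC(=O)C(C)(C)C)c(OC(=O)C(C)(C)C)c2)O)ccc1OC(=O)C(C)(C)C | intermediate
15 | hemiformal of 14 (secondary O–CH2–OH) | COc1cc([C@H]([C@@H](COC(C)=O)/C=C/c2ccc(OC(=O)C(C)(C)C)c(OC(=O)C(C)(C)C)c2)OCO)ccc1OC(=O)C(C)(C)C | intermediate
16 | O-methylidene oxocarbenium ion of 14, trifluoroacetate salt | COc1cc([C@H]([C@@H](COC(C)=O)/C=C/c2ccc(OC(=O)C(C)(C)C)c(OC(=O)C(C)(C)C)c2)[O+]=C)ccc1OC(=O)C(C)(C)C.[O-]C(=O)C(F)(F)F | intermediate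
17 | {(2S,3R,4S)-4-[(R)-[3,4-bis(pivaloyloxy)phenyl](trifluoroacetoxy)methyl]-2-(3-methoxy-4-pivaloyloxyphenyl)tetrahydrofuran-3-yl}methyl acetate | COc1cc([C@H]2OC[C@@H]([C@@H](OC(=O)C(F)(F)F)c3ccc(OC(=O)C(C)(C)C)c(OC(=O)C(C)(C)C)c3)[C@@H]2COC(C)=O)ccc1OC(=O)C(C)(C)C | intermediate
18 | 4-[(R)-hydroxy{(3S,4R,5S)-4-(hydroxymethyl)-5-(4-hydroxy-3-methoxyphenyl)tetrahydrofuran-3-yl}methyl]benzene-1,2-diol | COc1cc([C@H]2OC[C@@H]([C@@H](O)c3ccc(O)c(O)c3)[C@@H]2CO)ccc1O | target

**Step count and risks**

Total steps: 9. Longest linear sequence: 8 (steps 1, 2, 3, 5, 6, 7, 8, 9); step 4 is a one-step side branch.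

Steps most likely to fail:

1. Step 8. The benzylic cation may be captured only after rotation about C4–C7', which would erode the anti addition and give both carbinol epimers. It could also be intercepted by Friedel–Crafts attack of the guaiacyl ring (carbon para to OMe), or the oxocarbenium ion could drain away by 2-oxonia-Cope fragmentation. The fallback, aimed at the stereochemical leak, sets out from 17 obtained as a C7' epimer mixture and comes back at 18. NaHCO3 in MeOH at 0 °C should cleave only the trifluoroacetate and give {(2S,3R,4S)-4-{[3,4-bis(pivaloyloxy)phenyl](hydroxy)methyl}-2-(3-methoxy-4-pivaloyloxyphenyl)tetrahydrofuran-3-yl}methyl acetate as the epimer mixture F1. Dess–Martin periodinane (NaHCO3, CH2Cl2) should then give the aryl ketone {(2S,3R,4S)-4-[3,4-bis(pivaloyloxy)benzoyl]-2-(3-methoxy-4-pivaloyloxyphenyl)tetrahydrofuran-3-yl}methyl acetate F2, whose C4 can only relax to the all-trans ring. Zn(BH4)2 in Et2O at −40 °C should add hydride anti to C3 (Felkin–Anh, reinforced by chelation of the carbonyl with O1) to give the (R)-carbinol {(2S,3R,4S)-4-[(R)-[3,4-bis(pivaloyloxy)phenyl](hydroxy)methyl]-2-(3-methoxy-4-pivaloyloxyphenyl)tetrahydrofuran-3-yl}methyl acetate F3. The conditions of step 9 then deliver 18.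

2. Step 6. Hydride may attack the aryl pivalates alongside the imide (loss of protecting groups), and the basic medium may enolise the doubly activated C3–H before reduction. The fallback sets out from 12 and comes back at 13. Reduction is made deliberately exhaustive (excess LiBH4, THF/MeOH, rt) to give 4-[(1S,2R,3E)-4-(3,4-dihydroxyphenyl)-1-hydroxy-2-(hydroxymethyl)but-3-en-1-yl]-2-methoxyphenol F4. Phenol-selective Schotten–Baumann acylation (PivCl, aq. NaOH/CH2Cl2, Bu4NHSO4, 0 °C, under N2) should then reinstall the three aryl pivalates and leave both aliphatic hydroxyls free, which is 13.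

3. Step 2. The olefination may give Z alkene alongside E, and the basic ylide may accept a pivaloyl group from the aryl esters. The fallback sets out from 2 and comes back at 5. Non-basic, ester-tolerant Lombardo methylenation (Zn, CH2Br2, TiCl4, THF) should give 4-ethenyl-1,2-phenylene bis(2,2-dimethylpropanoate) F5. Cross-metathesis of F5 with but-3-enoic acid (second-generation Grubbs catalyst (H2IMes)(PCy3)Cl2Ru=CHPh, CH2Cl2, 40 °C) should then give the E acid 5 under thermodynamic control.

**Further compounds**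

F1 | step 8 | {(2S,3R,4S)-4-{[3,4-bis(pivaloyloxy)phenyl](hydroxy)methyl}-2-(3-methoxy-4-pivaloyloxyphenyl)tetrahydrofuran-3-yl}methyl acetate, carbinol epimer mixture | COc1cc([C@H]2OC[C@@H](C(O)c3ccc(OC(=O)C(C)(C)C)c(OC(=O)C(C)(C)C)c3)[C@@H]2COC(C)=O)ccc1OC(=O)C(C)(C)C
F2 | step 8 | {(2S,3R,4S)-4-[3,4-bis(pivaloyloxy)benzoyl]-2-(3-methoxy-4-pivaloyloxyphenyl)tetrahydrofuran-3-yl}methyl acetate | COc1cc([C@H]2OC[C@@H](C(=O)c3ccc(OC(=O)C(C)(C)C)c(OC(=O)C(C)(C)C)c3)[C@@H]2COC(C)=O)ccc1OC(=O)C(C)(C)C
F3 | step 8 | {(2S,3R,4S)-4-[(R)-[3,4-bis(pivaloyloxy)phenyl](hydroxy)methyl]-2-(3-methoxy-4-pivaloyloxyphenyl)tetrahydrofuran-3-yl}methyl acetate | COc1cc([C@H]2OC[C@@H]([C@@H](O)c3ccc(OC(=O)C(C)(C)C)c(OC(=O)C(C)(C)C)c3)[C@@H]2COC(C)=O)ccc1OC(=O)C(C)(C)C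
F4 | step 6 | 4-[(1S,2R,3E)-4-(3,4-dihydroxyphenyl)-1-hydroxy-2-(hydroxymethyl)but-3-en-1-yl]-2-methoxyphenol | COc1cc([C@H]([C@@H](CO)/C=C/c2ccc(O)c(O)c2)O)ccc1O
F5 | step 2 | 4-ethenyl-1,2-phenylene bis(2,2-dimethylpropanoate) | C=Cc1ccc(OC(=O)C(C)(C)C)c(OC(=O)C(C)(C)C)c1
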